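**Retrosynthetic overview**

1. Target 26 ⇐ primary allylic alcohol 23 by reductive 1,3-transposition, so the exocyclic methylene is unveiled last; 23 ⇐ ring B alkene 19 by epoxidation, chloride opening at C2 and OH→Br exchange at C3.
2. 19 ⇐ spiro vinylogous ester 12 by Stork–Danheiser addition of a CH2O unit, α′-bromination, cis-reduction and acetylation (ring A functionalised).
3. 12 ⇐ spiro enone 9 by conjugate reduction, enol triflate formation and methyl cross-coupling (C2=C3 alkene fixed on one arm).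
4. 9 ⇐ keto-aldehyde 8 by intramolecular aldol condensation; 8 ⇐ 6 + methyl vinyl ketone by a catalytic enantioselective intermolecular Michael addition (key C5–C6 bond, spiro stereocentre).
5. Ring order: ring A is the dimedone ring and is present from the start; ring B is closed second.

Assumption: of the two pseudo-enantiomeric cinchona squaramides, the quinine-derived one written in step 3 is taken to give (R)-8; if induction is opposite, the quinidine-derived catalyst is used.

Numbering: spiro[5.5]undecane numbering is used from 9 on (ring B = C1–C5, C6 = spiro carbon, ring A = C7–C11, C14 = the carbon that becomes the exocyclic methylene). C6 keeps its spatial arrangement throughout; its descriptor changes (R in 8, S in 9–16, R from 17) only through CIP priorities.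

**Route**

Step 1
Reactants: 1 dimedone (5,5-dimethylcyclohexane-1,3-dione); 2 2-methylpropan-1-ol
Product: 3 3-isobutoxy-5,5-dimethylcyclohex-2-en-1-one
Conditions: p-TsOH (cat.), toluene, reflux, Dean–Stark
Reagents that add atoms: none
Why: Acid-catalysed enol etherification of the 1,3-dione (vinylogous ester formation) driven by azeotropic removal of water; no stereocentre.

Step 2
Reactants: 3 3-isobutoxy-5,5-dimethylcyclohex-2-en-1-one; 4 ethyl formate
Product: 6 4-isobutoxy-2,2-dimethyl-6-oxocyclohex-4-ene-1-carbaldehyde (racemic; largely its hydroxymethylene enol), via lithium enolate 5 (not isolated)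
Conditions: LiN(i-Pr)2, THF, −78 °C; HCO2Et, −78 → 0 °C; AcOH quench
Reagents that add atoms: none
Why: Kinetic α′-deprotonation of the vinylogous ester and crossed Claisen condensation with the non-enolisable formate give the β-keto aldehyde; the new centre stays enolisable, so nothing is fixed yet.

Step 3
Reactants: 6 4-isobutoxy-2,2-dimethyl-6-oxocyclohex-4-ene-1-carbaldehyde; 7 methyl vinyl ketone (but-3-en-2-one)
Product: 8 (1R)-4-isobutoxy-2,2-dimethyl-6-oxo-1-(3-oxobutyl)cyclohex-4-ene-1-carbaldehyde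
Conditions: quinine-derived squaramide catalyst (10 mol%), CH2Cl2, −20 °C
Reagents that add atoms: none
Why: Intermolecular Michael addition of the soft 1,3-dicarbonyl enolate to the unhindered enone forms the C5–C6 bond, and the bifunctional catalyst (amine base plus hydrogen-bond donor) shields one enolate face to set the quaternary centre as R.

Step 4
Reactants: 8 (1R)-4-isobutoxy-2,2-dimethyl-6-oxo-1-(3-oxobutyl)cyclohex-4-ene-1-carbaldehyde
Product: 9 (6S)-9-isobutoxy-11,11-dimethylspiro[5.5]undeca-1,8-diene-3,7-dione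
Conditions: p-TsOH (10 mol%), toluene, 80 °C, Dean–Stark
Reagents that add atoms: none
Why: Acid-catalysed intramolecular aldol condensation of the methyl ketone onto the aldehyde closes ring B as a 4,4-disubstituted cyclohexenone without a nucleophile that could deformylate; C6 is untouched.

Step 5
Reactants: 9 (6S)-9-isobutoxy-11,11-dimethylspiro[5.5]undeca-1,8-diene-3,7-dione
Product: 11 (6S)-9-isobutoxy-11,11-dimethyl-7-oxospiro[5.5]undeca-2,8-dien-3-yl trifluoromethanesulfonate, via lithium enolate 10 (not isolated)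
Conditions: LiBH(s-Bu)3, THF, −78 °C; PhNTf2, −78 → 0 °C
Reagents that add atoms: N-phenylbis(trifluoromethanesulfonimide), O=S(=O)(N(c1ccccc1)S(=O)(=O)C(F)(F)F)C(F)(F)F
Why: Conjugate reduction of the ring B enone (the vinylogous ester is inert to the bulky hydride) gives the C2=C3 enolate regiospecifically and O-triflation traps it, so the alkene stays on the C1 arm and the spiro centre keeps its sense.

Step 6
Reactants: 11 (6S)-9-isobutoxy-11,11-dimethyl-7-oxospiro[5.5]undeca-2,8-dien-3-yl trifluoromethanesulfonate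
Product: 12 (6S)-9-isobutoxy-3,11,11-trimethylspiro[5.5]undeca-2,8-dien-7-one
Conditions: MeZnCl, Pd(PPh3)4 (5 mol%), THF, 50 °C
Reagents that add atoms: chloro(methyl)zinc, C[Zn]Cl
Why: Negishi cross-coupling of the enol triflate installs the C3 methyl without moving the alkene; no stereocentre is touched.

Step 7
Reactants: 12 (6S)-9-isobutoxy-3,11,11-trimethylspiro[5.5]undeca-2,8-dien-7-one
Product: 14 (6S)-7-[(methoxymethoxy)methyl]-3,11,11-trimethylspiro[5.5]undeca-2,7-dien-9-one, via tertiary carbinol 13 (not isolated)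
Conditions: Bu3SnCH2OCH2OMe, n-BuLi, THF, −78 °C; CeCl3; then 12, −78 → 0 °C; 1 M HCl, 23 °C
Reagents that add atoms: tributyl[(methoxymethoxy)methyl]stannane, CCCC[Sn](CCCC)(CCCC)COCOC; water, O
Why: Stork–Danheiser sequence: the (alkoxymethyl)cerium reagent from tin–lithium exchange adds 1,2 to the hindered ketone without enolising it, and acid hydrolysis of the enol ether with loss of water transposes the enone, placing C14 (as CH2OMOM) on C7.

Step 8
Reactants: 14 (6S)-7-[(methoxymethoxy)methyl]-3,11,11-trimethylspiro[5.5]undeca-2,7-dien-9-one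
Product: 17 (6R,10R)-10-bromo-7-[(methoxymethoxy)methyl]-3,11,11-trimethylspiro[5.5]undeca-2,7-dien-9-one, via lithium dienolate 15 (not isolated), via silyl dienol ether 16 (not isolated)
Conditions: LiN(i-Pr)2, THF, −78 °C; Me3SiCl; NBS, −78 → 0 °C
Reagents that add atoms: N-bromosuccinimide, O=C1CCC(=O)N1Br
Why: Kinetic α′-enolisation of the isophorone-type enone and electrophilic bromination of the silyl dienol ether put bromine on C10, and this epimerisable centre settles as the equatorial bromide cis to C1 (10R), the arrangement expected to be favoured while ring B is still a cyclohexene.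

Step 9
Reactants: 17 (6R,10R)-10-bromo-7-[(methoxymethoxy)methyl]-3,11,11-trimethylspiro[5.5]undeca-2,7-dien-9-one
Product: 18 (6R,9S,10R)-10-bromo-7-[(methoxymethoxy)methyl]-3,11,11-trimethylspiro[5.5]undeca-2,7-dien-9-ol
Conditions: i-Bu2AlH, CH2Cl2, −78 °C
Reagents that add atoms: none
Why: 1,2-Reduction of the α-bromo enone by the bulky hydride anti to the C–Br bond (Felkin–Anh/Cornforth control) gives the cis-bromohydrin and sets C9 as S.

Step 10
Reactants: 18 (6R,9S,10R)-10-bromo-7-[(methoxymethoxy)methyl]-3,11,11-trimethylspiro[5.5]undeca-2,7-dien-9-ol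
Product: 19 (6R,9S,10R)-10-bromo-7-[(methoxymethoxy)methyl]-3,11,11-trimethylspiro[5.5]undeca-2,7-dien-9-yl acetate
Conditions: Ac2O, Et3N, DMAP (cat.), CH2Cl2, 0 → 23 °C
Reagents that add atoms: acetic anhydride, CC(=O)OC(C)=O
Why: DMAP-catalysed acylation installs the target's acetate, which also masks C9–OH for the later Mitsunobu step; no stereocentre changes.

Step 11
Reactants: 19 (6R,9S,10R)-10-bromo-7-[(methoxymethoxy)methyl]-3,11,11-trimethylspiro[5.5]undeca-2,7-dien-9-yl acetate
Product: 20 (2R,3S,6R,9S,10R)-10-bromo-2,3-epoxy-7-[(methoxymethoxy)methyl]-3,11,11-trimethylspiro[5.5]undec-7-en-9-yl acetate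
Conditions: mCPBA, NaHCO3 (buffer), CH2Cl2, 0 °C
Reagents that add atoms: 3-chloroperbenzoic acid, O=C(OO)c1cccc(Cl)c1
Why: Prilezhaev epoxidation picks the electron-rich ring B alkene (the ring A alkene carries two allylic C–O groups and is hindered) and is expected on the face syn to C11, anti to the pseudo-axial C7 branch, giving the 2R,3S epoxide.

Step 12
Reactants: 20 (2R,3S,6R,9S,10R)-10-bromo-2,3-epoxy-7-[(methoxymethoxy)methyl]-3,11,11-trimethylspiro[5.5]undec-7-en-9-yl acetate
Product: 21 (2S,3S,6R,9S,10R)-10-bromo-2-chloro-3-hydroxy-7-[(methoxymethoxy)methyl]-3,11,11-trimethylspiro[5.5]undec-7-en-9-yl acetate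
Conditions: LiCl, AcOH, THF, 23 °C
Reagents that add atoms: lithium chloride, [Li+].[Cl-]
Why: Acid-assisted SN2 opening by chloride at the less substituted C2 in the trans-diaxial (Fürst–Plattner) mode inverts C2 and leaves the tertiary C3–O bond intact, giving the 2S chloride anti to the 3S alcohol.

Step 13
Reactants: 21 (2S,3S,6R,9S,10R)-10-bromo-2-chloro-3-hydroxy-7-[(methoxymethoxy)methyl]-3,11,11-trimethylspiro[5.5]undec-7-en-9-yl acetate
Product: 22 (2S,3S,6R,9S,10R)-3,10-dibromo-2-chloro-7-[(methoxymethoxy)methyl]-3,11,11-trimethylspiro[5.5]undec-7-en-9-yl acetate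
Conditions: Me2C=C(Br)NMe2, CH2Cl2, 0 → 23 °C
Reagents that add atoms: 1-bromo-N,N,2-trimethylprop-1-en-1-amine, CC(C)=C(Br)N(C)C
Why: Neutral activation of the tertiary alcohol as an alkoxy-iminium salt and ionisation assisted by the anti-periplanar chlorine give a chloronium ion that bromide opens at the tertiary carbon, so OH is replaced by Br with net retention (3S, Br trans to Cl).

Step 14
Reactants: 22 (2S,3S,6R,9S,10R)-3,10-dibromo-2-chloro-7-[(methoxymethoxy)methyl]-3,11,11-trimethylspiro[5.5]undec-7-en-9-yl acetate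
Product: 23 (2S,3S,6R,9S,10R)-3,10-dibromo-2-chloro-7-(hydroxymethyl)-3,11,11-trimethylspiro[5.5]undec-7-en-9-yl acetate
Conditions: ZnBr2, n-PrSH, CH2Cl2, 0 °C
Reagents that add atoms: none
Why: Lewis acid-promoted transacetalisation of the MOM ether to the thiol frees the primary allylic alcohol without touching the acetate or the halides; no stereocentre changes.

Step 15
Reactants: 23 (2S,3S,6R,9S,10R)-3,10-dibromo-2-chloro-7-(hydroxymethyl)-3,11,11-trimethylspiro[5.5]undec-7-en-9-yl acetate
Product: 26 9-acetylisoobtusol [(2S,3S,6R,9S,10R)-3,10-dibromo-2-chloro-3,11,11-trimethyl-7-methylidenespiro[5.5]undecan-9-yl acetate], via sulfonylhydrazine adduct 24 (not isolated), via allylic diazene 25 (not isolated)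
Conditions: PPh3, DEAD, 2-nitrobenzenesulfonylhydrazide, N-methylmorpholine, −30 → 23 °C
Reagents that add atoms: none
Why: Mitsunobu displacement of the primary allylic alcohol by the sulfonyl hydrazide, loss of sulfinic acid and retro-ene loss of N2 from the monoalkyl diazene (Myers reductive 1,3-transposition) deliver hydrogen to C8 and move the alkene to the exocyclic C7=C14 position regiospecifically; no stereocentre is touched.

**Compound list**

1 | dimedone (5,5-dimethylcyclohexane-1,3-dione) | CC1(C)CC(=O)CC(=O)C1 | starting material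
2 | 2-methylpropan-1-ol | CC(C)CO | starting material
3 | 3-isobutoxy-5,5-dimethylcyclohex-2-en-1-one | CC(C)COC1=CC(=O)CC(C)(C)C1 | intermediate
4 | ethyl formate | CCOC=O | starting material
5 | lithium enolate of 3 (C6 deprotonated; not isolated) | [Li+].[O-]C1=CC(C)(C)CC(OCC(C)C)=C1 | intermediate
6 | 4-isobutoxy-2,2-dimethyl-6-oxocyclohex-4-ene-1-carbaldehyde (racemic, enolised) | O=CC1C(=O)C=C(OCC(C)C)CC1(C)C | intermediate
7 | methyl vinyl ketone | C=CC(C)=O | starting material
8 | (1R)-4-isobutoxy-2,2-dimethyl-6-oxo-1-(3-oxobutyl)cyclohex-4-ene-1-carbaldehyde | O=C1C=C(OCC(C)C)CC(C)(C)[C@@]1(C=O)CCC(C)=O | intermediate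
9 | (6S)-9-isobutoxy-11,11-dimethylspiro[5.5]undeca-1,8-diene-3,7-dione | O=C1C=C(OCC(C)C)CC(C)(C)[C@@]12CCC(=O)C=C2 | intermediate
10 | lithium (6S)-9-isobutoxy-11,11-dimethyl-7-oxospiro[5.5]undeca-2,8-dien-3-olate (not isolated) | O=C1C=C(OCC(C)C)CC(C)(C)[C@@]12CCC([O-])=CC2.[Li+] | intermediate
11 | (6S)-9-isobutoxy-11,11-dimethyl-7-oxospiro[5.5]undeca-2,8-dien-3-yl trifluoromethanesulfonate | O=C1C=C(OCC(C)C)CC(C)(C)[C@@]12CCC(OS(=O)(=O)C(F)(F)F)=CC2 | intermediate
12 | (6S)-9-isobutoxy-3,11,11-trimethylspiro[5.5]undeca-2,8-dien-7-one | O=C1C=C(OCC(C)C)CC(C)(C)[C@@]12CCC(C)=CC2 | intermediate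
13 | (6S)-9-isobutoxy-7-[(methoxymethoxy)methyl]-3,11,11-trimethylspiro[5.5]undeca-2,8-dien-7-ol (C7 epimers; not isolated) | COCOCC1(O)C=C(OCC(C)C)CC(C)(C)[C@@]12CCC(C)=CC2 | intermediate
14 | (6S)-7-[(methoxymethoxy)methyl]-3,11,11-trimethylspiro[5.5]undeca-2,7-dien-9-one | COCOCC1=CC(=O)CC(C)(C)[C@@]12CCC(C)=CC2 | intermediate
15 | lithium (6S)-7-[(methoxymethoxy)methyl]-3,11,11-trimethylspiro[5.5]undeca-2,7,9-trien-9-olate (not isolated) | COCOCC1=CC([O-])=CC(C)(C)[C@@]12CCC(C)=CC2.[Li+] | intermediate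
16 | (6S)-7-[(methoxymethoxy)methyl]-3,11,11-trimethyl-9-(trimethylsilyloxy)spiro[5.5]undeca-2,7,9-triene (not isolated) | COCOCC1=CC(O[Si](C)(C)C)=CC(C)(C)[C@@]12CCC(C)=CC2 | intermediate
17 | (6R,10R)-10-bromo-7-[(methoxymethoxy)methyl]-3,11,11-trimethylspiro[5.5]undeca-2,7-dien-9-one | COCOCC1=CC(=O)[C@H](Br)C(C)(C)[C@@]12CCC(C)=CC2 | intermediate
18 | (6R,9S,10R)-10-bromo-7-[(methoxymethoxy)methyl]-3,11,11-trimethylspiro[5.5]undeca-2,7-dien-9-ol | COCOCC1=C[C@H](O)[C@H](Br)C(C)(C)[C@@]12CCC(C)=CC2 | intermediate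
19 | (6R,9S,10R)-10-bromo-7-[(methoxymethoxy)methyl]-3,11,11-trimethylspiro[5.5]undeca-2,7-dien-9-yl acetate | COCOCC1=C[C@H](OC(C)=O)[C@H](Br)C(C)(C)[C@@]12CCC(C)=CC2 | intermediate
20 | (2R,3S,6R,9S,10R)-10-bromo-2,3-epoxy-7-[(methoxymethoxy)methyl]-3,11,11-trimethylspiro[5.5]undec-7-en-9-yl acetate | COCOCC1=C[C@H](OC(C)=O)[C@H](Br)C(C)(C)[C@@]12CC[C@]3(C)O[C@@H]3C2 | intermediate
21 | (2S,3S,6R,9S,10R)-10-bromo-2-chloro-3-hydroxy-7-[(methoxymethoxy)methyl]-3,11,11-trimethylspiro[5.5]undec-7-en-9-yl acetate | COCOCC1=C[C@H](OC(C)=O)[C@H](Br)C(C)(C)[C@@]12CC[C@](C)(O)[C@@H](Cl)C2 | intermediate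
22 | (2S,3S,6R,9S,10R)-3,10-dibromo-2-chloro-7-[(methoxymethoxy)methyl]-3,11,11-trimethylspiro[5.5]undec-7-en-9-yl acetate | COCOCC1=C[C@H](OC(C)=O)[C@H](Br)C(C)(C)[C@@]12CC[C@](C)(Br)[C@@H](Cl)C2 | intermediate
23 | (2S,3S,6R,9S,10R)-3,10-dibromo-2-chloro-7-(hydroxymethyl)-3,11,11-trimethylspiro[5.5]undec-7-en-9-yl acetate | OCC1=C[C@H](OC(C)=O)[C@H](Br)C(C)(C)[C@@]12CC[C@](C)(Br)[C@@H](Cl)C2 | intermediate
24 | N-allylic N-(2-nitrobenzenesulfonyl)hydrazine from 23 (C14–N bond; not isolated) | NN(CC1=C[C@H](OC(C)=O)[C@H](Br)C(C)(C)[C@@]12CC[C@](C)(Br)[C@@H](Cl)C2)S(=O)(=O)c3ccccc3[N+](=O)[O-] | intermediate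
25 | allylic monoalkyl diazene from 24 (not isolated) | N=NCC1=C[C@H](OC(C)=O)[C@H](Br)C(C)(C)[C@@]12CC[C@](C)(Br)[C@@H](Cl)C2 | intermediate
26 | 9-acetylisoobtusol, (2S,3S,6R,9S,10R)-3,10-dibromo-2-chloro-3,11,11-trimethyl-7-methylidenespiro[5.5]undecan-9-yl acetate | C=C1C[C@H](OC(C)=O)[C@H](Br)C(C)(C)[C@@]12CC[C@](C)(Br)[C@@H](Cl)C2 | target

**Summary**

Total step count: 15. Longest linear sequence: 15 steps (1 → 26).

Steps most likely to fail, each with one fallback:

Step 3 (Michael addition at a neopentyl donor; rate and enantioselectivity are unproven for this substrate). The fallback sets out from 3 and builds the quaternary centre by alkylation and palladium-catalysed decarboxylative allylation instead. Alkylation of the lithium enolate of 3 with 4-iodo-2-methylbut-1-ene gives racemic 3-isobutoxy-5,5-dimethyl-6-(3-methylbut-3-en-1-yl)cyclohex-2-en-1-one F1. A second deprotonation and O-acylation with allyl chloroformate give allyl [5-isobutoxy-3,3-dimethyl-2-(3-methylbut-3-en-1-yl)cyclohexa-1,5-dien-1-yl] carbonate F2. Pd2(dba)3 with the electron-poor (R)-tert-butyl-PHOX ligand (antipode chosen by the observed sense of induction) then gives (6S)-6-allyl-3-isobutoxy-5,5-dimethyl-6-(3-methylbut-3-en-1-yl)cyclohex-2-en-1-one F3. Ring-closing metathesis with the second-generation Grubbs catalyst closes ring B and comes back to the route at 12, skipping 6–11.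

Step 7 (1,2-addition of the alkoxymethyl nucleophile to a ketone flanked by the spiro carbon). The fallback sets out from 12 and brings in C14 as a methyl group, oxidising it afterwards. MeLi/CeCl3 followed by aqueous HCl gives (6S)-3,7,11,11-tetramethylspiro[5.5]undeca-2,7-dien-9-one F4. Soft enolisation with TBSOTf/Et3N gives the extended dienol ether (6S)-9-[(tert-butyldimethylsilyl)oxy]-3,11,11-trimethyl-7-methylidenespiro[5.5]undeca-2,8-diene F5. Vinylogous Rubottom oxidation with dimethyldioxirane at −78 °C and mild acid work-up give (6S)-7-(hydroxymethyl)-3,11,11-trimethylspiro[5.5]undeca-2,7-dien-9-one F6. MOMCl/i-Pr2NEt then comes back to the route at 14.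

Step 13 (tertiary alcohol to tertiary bromide next to a chloride; elimination or loss of configuration is possible). The fallback sets out from 19 and replaces steps 11–13 by a one-step bromochlorination of the ring B alkene (NBS, Et4NCl, CH2Cl2, −78 °C). It relies on bromonium formation anti to the C7 branch and trans-diaxial opening by chloride at C2, with the regioisomer removed by chromatography. It comes back to the route at 22 and makes no compound outside the list (none F0).

**Further compounds**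

F1 | step 3 | 3-isobutoxy-5,5-dimethyl-6-(3-methylbut-3-en-1-yl)cyclohex-2-en-1-one (racemic) | O=C1C=C(OCC(C)C)CC(C)(C)C1CCC(C)=C
F2 | step 3 | allyl [5-isobutoxy-3,3-dimethyl-2-(3-methylbut-3-en-1-yl)cyclohexa-1,5-dien-1-yl] carbonate | C=CCOC(=O)OC1=C(CCC(C)=C)C(C)(C)CC(OCC(C)C)=C1
F3 | step 3 | (6S)-6-allyl-3-isobutoxy-5,5-dimethyl-6-(3-methylbut-3-en-1-yl)cyclohex-2-en-1-one | O=C1C=C(OCC(C)C)CC(C)(C)[C@@]1(CC=C)CCC(C)=C
F4 | step 7 | (6S)-3,7,11,11-tetramethylspiro[5.5]undeca-2,7-dien-9-one | CC1=CC(=O)CC(C)(C)[C@@]12CCC(C)=CC2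
F5 | step 7 | (6S)-9-[(tert-butyldimethylsilyl)oxy]-3,11,11-trimethyl-7-methylidenespiro[5.5]undeca-2,8-diene | C=C1C=C(O[Si](C)(C)C(C)(C)C)CC(C)(C)[C@@]12CCC(C)=CC2
F6 | step 7 | (6S)-7-(hydroxymethyl)-3,11,11-trimethylspiro[5.5]undeca-2,7-dien-9-one | OCC1=CC(=O)CC(C)(C)[C@@]12CCC(C)=CC2
F0 | step 13 | none | none
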